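Read at 5.0 min or at 20 min, this is one charge under two names, alder and elm: racemic G and D (mirror images) over solid Z, which dissolves to X, and X turns G into L.

| flask | G | D | Z | remark | time |
|---|---|---|---|---|---|
| midnight | 0.14 M | 0.14 M | 0.20 M | run made earlier |  |
| dawn | 0.22 M | 0.22 M | 0.20 M | run made earlier |  |
| spring | 0.10 M | 0.10 M | 0.10 M | run made earlier |  |
| elm | 0.10 M | 0.10 M | 0.200 M |  | 20 min |
| alder | 0.10 M | 0.10 M | 0.200 M |  | 5.0 min |

| run | time / min | D / % | G / % | L / % |
|---|---|---|---|---|
| midnight | 1.00 | 41.1 | 30.2 | 29.1 |
| midnight | 2.00 | 28.8 | 18.7 | 50.0 |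
| midnight | 5.00 | 14.1 | 15.1 | 70.0 |
| midnight | 12.0 | 13.9 | 15.2 | 70.3 |
| dawn | 3.00 | 28.1 | 26.8 | 44.9 |
| dawn | 6.00 | 27.3 | 26.8 | 44.1 |
| dawn | 10.0 | 26.6 | 26.6 | 45.3 |
| dawn | 12.0 | 27.1 | 26.8 | 43.9 |
| spring | 1.50 | 33.3 | 21.1 | 43.7 |
| spring | 4.00 | 24.6 | 25.4 | 48.9 |
| spring | 8.00 | 25.3 | 25.0 | 48.9 |
| spring | 12.0 | 24.8 | 25.9 | 48.8 |

(each reading ± 0.5 percentage points)

- X is single-handed; G and D are mirror images of each other, charged as a racemate, each of them at the stated concentration
- given per volume of solution although it is solid: Z
- at the start none of Z is in solution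
- an excess is the difference of the two amounts in percent of their sum
- an excess is below zero if the other one leads
- the handed part of X does not stay in what it makes, so the products of the two hands are mirror images too

- which of the two ends with the higher excess of D over G among what is left of the two ("neither" if they lie within 2 percentage points) (elm / alder / neither)
- excess of D over G among what is left of the two at the end, elm
- excess of D over G among what is left of the two at the end, alder

While L forms, G drops behind D. Afterwards the two meet again: in spring G climbs from 21.1% to 25.4%. The end state is racemic, so what you need is the distance from it when you stop.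

Take midnight between its first two readings. L gains 0.209 min⁻¹ of the charge, the gap D minus G holds near 11 percentage points, and mean G is 24.4%. Gain over gap is r, the relaxation rate of the pair, 1.99 min⁻¹. Gain over G is w, the pseudo-first-order pull on G, 0.855 min⁻¹. The excess E of D over G stands where r's loss meets w's gain: E is the root of r squared plus w squared, less r, over w.

My own figure for alder, with midnight's w, is 20.6%. For elm I expect nearly zero, provided w has died away by 20 min: with w at zero, the same root gives E of zero. So stop alder on time; don't let it stand.

The forecast gives 0.5% for elm and 15% for alder, below mine, with alder ahead: “some excess should remain”.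

The flask gives 1.48% in elm and 27.6% in alder, so alder leads; Q and J are further products.

    X + G → L (k = 1.30 M⁻¹ s⁻¹)
    G ⇌ D (k = 0.0170 s⁻¹)
    X + D → Q (k = 0.0170 M⁻¹ s⁻¹)
    2 X → J (k = 0.0140 M⁻¹ s⁻¹)
    Z ⇌ X, rate k5*(cs5 - [X]) while solid is left; crystals form when [X] > cs5 (solubility = 17.0 mM, k = 0.210 s⁻¹)

Alder's X of 0.0161 M makes w 1.25 min⁻¹, above midnight's reading, and r then gives 28.8%; the forecast lies 13 points under the flask. Elm's X of 7.35 × 10⁻⁴ M makes w 0.0573 min⁻¹, and r gives 1.44%. The neighbour charged with 0.050 M of Z holds X at 0 M by 20.0 min, so its w is zero and the same reckoning leaves no excess. It stands at 0%, with G at 37.5% and D at 37.5%.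

The data come from a simulation for an exercise; scatter was added.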